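## Retrosynthetic overview

- Penithochromone T is eugenin (5-hydroxy-7-methoxy-2-methylchromone) joined to a C8 ω-oxo-enoate. The one skeletal disconnection is the CH2–CH(OH) bond between the methylene on chromone C2 and the carbinol carbon (C9–C8 of the nonenoic acid), a vinylogous aldol retron.
- Enabling feature: the C2-methyl carbon is vinylogous to the C4 carbonyl through C2=C3 of the γ-pyranone ring. O4-silylation and deprotonation give an exocyclic silyl dienol ether (2-methylidene-2H-chromene) that regains the pyranone when the C–C bond forms; a chiral Ti(IV) catalyst sets C8 (R) in the same event.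
- No ring is formed in the route. The benzopyranone bicycle comes intact from noreugenin (7-O-methylation, then transient bis-silylation that also masks the peri 5-OH). The aldehyde arm comes from ε-caprolactone (partial reduction/Wittig, then oxidation).
- The acid is carried as an allyl ester and released last under neutral Pd(0) conditions, because the product is a vinylogous β-hydroxy ketone that is sensitive to base and acid.

Key step: step 5

Remark on the chemistry (assumption): the sense of induction of the titanium catalyst with the new dienol ether is assigned by analogy with its dienolate additions. Step 5 means the ligand antipode that leaves the Si face of the aldehyde (O > C7 > H) open and so leads to 8R; this would be confirmed by a Mosher ester analysis of 10. Both antipodes of the ligand L* (2-[(3-bromo-5-tert-butyl-2-hydroxybenzylidene)amino]-2'-hydroxy-1,1'-binaphthyl) are accessible.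

## Route

Step 1
Reactants: 1 noreugenin (5,7-dihydroxy-2-methyl-4H-chromen-4-one)
Product: 2 eugenin (5-hydroxy-7-methoxy-2-methyl-4H-chromen-4-one)
Conditions: MeI (1.05 equiv), K2CO3 (1.1 equiv), acetone, 50 °C
Reagents that add atoms: iodomethane, CI
Why: Williamson ether synthesis; the free, more acidic 7-OH is alkylated, while the 5-OH is held in a hydrogen bond to the C4 carbonyl and should not react with one equivalent of MeI.

Step 2
Reactants: 2 eugenin
Product: 3 7-methoxy-2-methylidene-4,5-bis(trimethylsilyloxy)-2H-chromene
Conditions: TMSOTf (2.3 equiv), Et3N (3 equiv), Et2O, 0 °C → rt; ammonium triflate layer separated under Ar, upper layer concentrated, used crude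
Reagents that add atoms: trimethylsilyl trifluoromethanesulfonate, C[Si](C)(C)OS(=O)(=O)C(F)(F)F
Why: Soft enolization (silyl dienol ether formation, as in the preparation of bis-silyl dienol ethers of 1,3-dicarbonyl compounds): silylation of the 5-OH and of the C4 carbonyl gives a 4-silyloxy-2-methylbenzopyrylium, whose acidic 2-methyl group is deprotonated by Et3N to the neutral anhydrobase.

Step 3
Reactants: 4 ε-caprolactone (oxepan-2-one); 5 allyl (triphenylphosphoranylidene)acetate
Product: 7 allyl (2E)-8-hydroxyoct-2-enoate, via 6-hydroxyhexanal 6 (not isolated)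
Conditions: DIBAL-H (1.05 equiv), CH2Cl2, −78 °C; MeOH (quench); then 5 (1.3 equiv), −78 °C → rt; aq. Rochelle salt
Reagents that add atoms: none
Why: Partial reduction of the lactone stops at the aluminium hemiacetal at −78 °C; its collapse on warming releases the hydroxy aldehyde for a Wittig olefination, and the stabilized ylide should give the E-enoate.

Step 4
Reactants: 7 allyl (2E)-8-hydroxyoct-2-enoate
Product: 8 allyl (2E)-8-oxooct-2-enoate
Conditions: TEMPO (10 mol %), PhI(OAc)2 (1.1 equiv), CH2Cl2, rt
Reagents that add atoms: none
Why: TEMPO/PhI(OAc)2 (oxoammonium-mediated) oxidation of the primary alcohol should stop at the aldehyde in anhydrous CH2Cl2 and leave the enoate and the allyl ester untouched.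

Step 5
Reactants: 3 7-methoxy-2-methylidene-4,5-bis(trimethylsilyloxy)-2H-chromene (1.3 equiv); 8 allyl (2E)-8-oxooct-2-enoate
Product: 10 allyl (2E,8R)-8-hydroxy-9-(5-hydroxy-7-methoxy-4-oxo-4H-chromen-2-yl)non-2-enoate, via bis-TMS aldol adduct 9 (not isolated)
Conditions: Ti(OiPr)4/L*/3,5-di-tert-butylsalicylic acid (1:1:1, preformed, 5 mol %, Si-face-selective antipode), Et2O, −10 → 0 °C; then 1 M aq. HCl, THF, 0 °C
Reagents that add atoms: none
Why: Proposed new method: the Ti(IV) centre binds the aldehyde of 8 and the exocyclic CH2 terminus of the dienol ether 3 (O1–C2(=CH2)–C3=C4–OSi) attacks it in an open transition state, giving a 4-silyloxybenzopyrylium whose silyl group is passed by the catalyst's salicylate to the titanium aldolate, so that the pyranone is restored, 9 is released and the catalyst turns over; aqueous acid then removes both Me3Si groups. The closest known reaction type is the catalytic enantioselective vinylogous Mukaiyama aldol (dienolate) addition of the exocyclic O-silyl dienolate of 2,2,6-trimethyl-1,3-dioxin-4-one to aldehydes with this class of titanium complex; 3, a γ-pyranone anhydrobase, is its benzo-fused analogue and has not yet been used in it. No ring is closed; the heterocycle is only re-aromatized, which is the driving force. The new stereocenter C8 is set under catalyst control, the binaphthyl ligand shielding one face of the bound aldehyde so that the Si face is attacked, which gives 8R. The step needs γ- over α-regioselectivity, secured because only attack through the exocyclic carbon regenerates the pyranone while C3 is flanked and gains no aromaticity, and aldehyde over enoate chemoselectivity, secured by the much higher electrophilicity of the aldehyde. Enantioface selection with an unbranched aldehyde rests on the catalyst alone and is the open point of the step.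

Step 6
Reactants: 10 allyl (2E,8R)-8-hydroxy-9-(5-hydroxy-7-methoxy-4-oxo-4H-chromen-2-yl)non-2-enoate
Product: 11 penithochromone T, (2E,8R)-8-hydroxy-9-(5-hydroxy-7-methoxy-4-oxo-4H-chromen-2-yl)non-2-enoic acid
Conditions: Pd(PPh3)4 (5 mol %), N-methylaniline (3 equiv), THF, rt; aq. citric acid work-up
Reagents that add atoms: none
Why: Tsuji–Trost deallylation; Pd(0) ionizes the allyl ester to a π-allyl complex and the carboxylate, the weakly basic amine traps the allyl group, and the neutral conditions should avoid retro-aldol cleavage or dehydration of the vinylogous β-hydroxy ketone and leave C8 untouched.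

## Compound list

1 | noreugenin (5,7-dihydroxy-2-methyl-4H-chromen-4-one) | Cc1cc(=O)c2c(O)cc(O)cc2o1 | starting material
2 | eugenin (5-hydroxy-7-methoxy-2-methyl-4H-chromen-4-one) | COc1cc(O)c2c(=O)cc(C)oc2c1 | intermediate
3 | 7-methoxy-2-methylidene-4,5-bis(trimethylsilyloxy)-2H-chromene | C=C1C=C(O[Si](C)(C)C)c2c(O[Si](C)(C)C)cc(OC)cc2O1 | intermediate
4 | ε-caprolactone (oxepan-2-one) | O=C1CCCCCO1 | starting material
5 | allyl (triphenylphosphoranylidene)acetate | C=CCOC(=O)C=P(c1ccccc1)(c1ccccc1)c1ccccc1 | starting material
6 | 6-hydroxyhexanal (not isolated) | O=CCCCCCO | intermediate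
7 | allyl (2E)-8-hydroxyoct-2-enoate | C=CCOC(=O)/C=C/CCCCCO | intermediate
8 | allyl (2E)-8-oxooct-2-enoate | C=CCOC(=O)/C=C/CCCCC=O | intermediate
9 | bis-TMS aldol adduct, allyl (2E,8R)-9-[7-methoxy-4-oxo-5-(trimethylsilyloxy)-4H-chromen-2-yl]-8-(trimethylsilyloxy)non-2-enoate (not isolated) | COc1cc(O[Si](C)(C)C)c2c(=O)cc(C[C@H](O[Si](C)(C)C)CCCC/C=C/C(=O)OCC=C)oc2c1 | intermediate
10 | allyl (2E,8R)-8-hydroxy-9-(5-hydroxy-7-methoxy-4-oxo-4H-chromen-2-yl)non-2-enoate | COc1cc(O)c2c(=O)cc(C[C@H](O)CCCC/C=C/C(=O)OCC=C)oc2c1 | intermediate
11 | penithochromone T, (2E,8R)-8-hydroxy-9-(5-hydroxy-7-methoxy-4-oxo-4H-chromen-2-yl)non-2-enoic acid | COc1cc(O)c2c(=O)cc(C[C@H](O)CCCC/C=C/C(=O)O)oc2c1 | target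

## Step count and risks

Total steps: 6. Longest linear sequence: 4 steps (1 → 2 → 5 → 6, or equally 3 → 4 → 5 → 6).

Steps most likely to fail:

1. Step 5 (Proposed new method). What may go wrong: poor enantiofacial discrimination with an unbranched aldehyde, or arrest of turnover if the C5 silyl group migrates and the peri O5/O4 pair chelates titanium. Fallback with known chemistry, setting out from 2 and 8 and coming back at 10: the bond is made without asymmetric induction and the stereocenter is set afterwards. Eugenin 2 is converted with LiHMDS (2.2 equiv, THF, −78 °C) into its phenoxide/dienolate dianion (lateral metalation of 2-methylchromones), which adds to 8 to give the racemic aldol rac-allyl (2E)-8-hydroxy-9-(5-hydroxy-7-methoxy-4-oxo-4H-chromen-2-yl)non-2-enoate F1. Dess–Martin oxidation gives the ketone allyl (2E)-9-(5-hydroxy-7-methoxy-4-oxo-4H-chromen-2-yl)-8-oxonon-2-enoate F2. Reduction with an (R)-selective ketoreductase from a commercial panel (NADP+, isopropanol recycling, pH 7 buffer/DMSO, 30 °C) returns 10.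

2. Step 2. What may go wrong: protonation of the dienol ether at the exocyclic carbon or cleavage of the peri aryl silyl ether during salt removal and concentration, which returns 2. Fallback setting out from 2 and coming back at 11: the phenol is masked by a group that the last step removes anyway, so that only one silyl group is needed. Allyl bromide/K2CO3/DMF at 60 °C gives 5-(allyloxy)-7-methoxy-2-methyl-4H-chromen-4-one F3. TMSOTf/Et3N gives 5-(allyloxy)-7-methoxy-2-methylidene-4-(trimethylsilyloxy)-2H-chromene F4. Addition to 8 under the conditions of step 5 gives the silyl ether allyl (2E,8R)-9-[5-(allyloxy)-7-methoxy-4-oxo-4H-chromen-2-yl]-8-(trimethylsilyloxy)non-2-enoate F5, and the acid work-up gives allyl (2E,8R)-9-[5-(allyloxy)-7-methoxy-4-oxo-4H-chromen-2-yl]-8-hydroxynon-2-enoate F6. Pd(PPh3)4/N-methylaniline then removes the allyl ether and the allyl ester together to give 11.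

3. Step 3. What may go wrong: over-reduction of the lactone to the diol and oligomerization of the hydroxy aldehyde before olefination. Fallback setting out from 5 and coming back at 7: the aldehyde is approached from the alcohol side. Purchased hexane-1,6-diol (3 equiv) is oxidized with TEMPO/PhI(OAc)2 in CH2Cl2 in the presence of ylide 5 (tandem oxidation–Wittig olefination). The 6-hydroxyhexanal 6 formed in the flask is trapped as it appears, and 7 is separated from excess diol and from the doubly olefinated diester.

Further compounds
F1 | step 5 | rac-allyl (2E)-8-hydroxy-9-(5-hydroxy-7-methoxy-4-oxo-4H-chromen-2-yl)non-2-enoate | COc1cc(O)c2c(=O)cc(CC(O)CCCC/C=C/C(=O)OCC=C)oc2c1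
F2 | step 5 | allyl (2E)-9-(5-hydroxy-7-methoxy-4-oxo-4H-chromen-2-yl)-8-oxonon-2-enoate | COc1cc(O)c2c(=O)cc(CC(=O)CCCC/C=C/C(=O)OCC=C)oc2c1
F3 | step 2 | 5-(allyloxy)-7-methoxy-2-methyl-4H-chromen-4-one | C=CCOc1cc(OC)cc2oc(C)cc(=O)c12
F4 | step 2 | 5-(allyloxy)-7-methoxy-2-methylidene-4-(trimethylsilyloxy)-2H-chromene | C=C1C=C(O[Si](C)(C)C)c2c(OCC=C)cc(OC)cc2O1
F5 | step 2 | allyl (2E,8R)-9-[5-(allyloxy)-7-methoxy-4-oxo-4H-chromen-2-yl]-8-(trimethylsilyloxy)non-2-enoate | C=CCOc1cc(OC)cc2oc(C[C@H](O[Si](C)(C)C)CCCC/C=C/C(=O)OCC=C)cc(=O)c12
F6 | step 2 | allyl (2E,8R)-9-[5-(allyloxy)-7-methoxy-4-oxo-4H-chromen-2-yl]-8-hydroxynon-2-enoate | C=CCOc1cc(OC)cc2oc(C[C@H](O)CCCC/C=C/C(=O)OCC=C)cc(=O)c12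
F0 | step 3 | none | none
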